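**Compound numbering used throughout:** 1 3,4,5-trimethoxyphenol; 2 the hydroxyacetophenone; 3 diethyl oxalate; 4 the dioxobutanoate; 5 the chromone ester; 6 the chromone acid; 7 its acid chloride; 8 the diazoketone; 9 the methoxyacetyl chromone; 10 the enol triflate; 11 hexabutylditin; 12 the alkenylstannane; 13 dimethyl squarate; 14 the hydroxycyclobutenone; 15 the chlorocyclobutenone; 16 the coupled alkenylcyclobutenone; 17 the dienylketene; 18 the cyclohexadienone; 19 5-O-methylpsiadiarabicin; 20 psiadiarabicin.

## Analysis of the target

Psiadiarabicin (20) is a flavone, a benzo-fused 4-pyranone (rings A and C) that carries a phenyl ring B on C2, and it has no stereocentre, so the whole task is the placement of seven oxygen substituents. Ring A bears a hydroxyl at C5, hydrogen-bonded to the C4 carbonyl, and methoxy groups at C6 and C7. Ring B is oxygenated on four adjacent carbons, with methoxy groups at C2', C4' and C5' and a free hydroxyl at C3', and C6'–H is its only hydrogen. The pyranone is electrophilic at C2 and is opened by strong nucleophiles or hot alkali, both benzene rings are electron-rich and easily halogenated or oxidised, and the five methyl ethers restrict the use of strong Lewis acids. The 5-hydroxyl is not the difficulty, because a methyl ether peri to the carbonyl can be removed selectively at the end. The difficulty is the 3'-hydroxyl, which sits between two methyl ethers on a ring that offers no handle for selective demethylation or for regioselective substitution of a simpler arene. The strategy rests on reading C3'(OH)–C4'(OMe)–C5'(OMe)–C6'(H) as the carbonyl carbon, the two enol-ether carbons and the sp3 CH of a 2,3-dimethoxycyclobutenone, and C1'–C2'(OMe) as a methoxyvinyl group already attached to C2 of the chromone, so that a ring B assembled from these pieces must carry its free hydroxyl at C3'.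

## Retrosynthetic reasoning

**20 to 19 (O–CH3 at C5).** The last bond cut is the methyl–oxygen bond at C5. This ether is the only one that can hold a Lewis acid in a chelate with the C4 carbonyl, so it is the one methyl group that can be removed in the presence of five others. Carrying ring A as its 5,6,7-trimethyl ether keeps every earlier intermediate free of ring A phenols and lets ring A come from the symmetrical phenol 1.

**19 to 12 and 15 (C1'–C6' and C2'–C3').** Ring B is cut at two bonds. C2'–C3' is opened by a retro-6π electrocyclisation, which passes through dienone 18 to dienylketene 17, and the ketene is folded back by a retro-4π opening to the 4-alkenylcyclobutenone 16. The C1'–C6' bond of 16 is then cut to alkenylstannane 12 and chlorocyclobutenone 15. These cuts are preferred to any other because they deliver the C3' oxygen as a carbonyl and its two neighbours as methyl ethers, so the differentiation is built into the carbon skeleton. The carbon that carries tin in 12 becomes C1', the carbon that carries chlorine in 15 becomes C6', and the ketene carbon can bond only to the methoxyvinyl terminus, so the substitution pattern follows from constitution. The forward reaction has to couple a hindered, push-pull stannane with a labile allylic chloride and then open and reclose the ring in the same flask.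

**15 to 14 to 13.** The C–Cl bond of 15 goes back to the C–OH bond of 14, and that to one carbonyl of dimethyl squarate 13. The two carbonyls of 13 are equivalent, so monoreduction raises no regiochemical question. Both 14 and 15 ionise easily to an alkoxy-stabilised cyclobutenyl cation, so the forward steps must avoid acid and 15 must be used at once.

**12 to 10 to 9 (C–Sn, then C–OTf).** The C–Sn bond is traced to the C–O bond of enol triflate 10, and 10 to ketone 9. Introducing tin by halogenating a methoxyvinyl side chain was rejected, because the electrophile would have to choose between the side-chain carbon, C3 of the pyranone and C8 of ring A. Ketone 9 has a single enolisable carbon, so the position of the triflate, and hence of tin, is fixed by constitution.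

**9 to 8 to 6 (C–OMe, then C–C).** The methoxy C–O bond of 9 is cut by a retro O–H insertion to diazoketone 8, and the bond between the acyl carbon and the diazo carbon is cut to acid 6 through its chloride 7. This brings in the future C2' as a one-carbon diazo unit and its methoxy group by insertion, without any organometallic reagent that could attack the pyranone.

**6 to 5 to 2 and 3 (ring C).** Acid 6 comes from ester 5. Ring C of 5 is cut at O1–C2 and C2–C3, which gives hydroxyacetophenone 2 and diethyl oxalate 3 through the dioxobutanoate 4. Oxalate 3 supplies C2 and the carbon that becomes C1' in one piece. The forward Claisen condensation and cyclodehydration is the standard entry to chromone-2-carboxylates.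

**2 to 1 (C4–C4a).** The acetyl group is removed from 2 to give phenol 1. Both positions ortho to the hydroxyl of 1 are equivalent and the para position is blocked, so C-acetylation can give only 2.

## Alternatives that were turned down

Alternative 1: Ring A is cut at C7–C8 and C5–C6. What remains is a 4-pyranone that already carries ring B, methyl 6-[3-(benzyloxy)-2,4,5-trimethoxyphenyl]-2-methyl-4-oxo-4H-pyran-3-carboxylate A1, together with methyl methoxyacetate A2 as the source of C6, C7 and the 6-methoxy group. In the forward direction the carbanion formed at the 2-methyl group of A1 would be acylated by A2, which makes the C8–C7 bond. The methoxy-substituted enolate carbon created in this way would then close onto the ester at C3 of the pyranone in a Dieckmann reaction (C6–C5), and tautomerisation would leave ring A aromatic in 3'-benzyloxy-5,7-dihydroxy-6,2',4',5'-tetramethoxyflavone A3. In its favour, only enolate chemistry is needed, with no tin and no strained ring, and A3 has its 5-hydroxyl free and chelated, while its unchelated 7-hydroxyl should accept a methyl group selectively. Against it, A1 requires a ring B whose 3'-oxygen is already singled out as a benzyl ether. That is the central problem of the target, and this plan moves it into an arene synthesis in which nearly equivalent ring positions or several methyl ethers have to be told apart. The double deprotonation of A1 also takes place next to a pyranone that strong base opens, A2 can condense with itself, and a methylation and a debenzylation still follow A3. Compared with the chosen route, this plan is stronger in the end-game on ring A (no demethylation) and in avoiding organotin. The chosen route offers instead a ring B whose hydroxyl is differentiated by mechanism and not by protecting-group manipulation, and it needs no protecting group apart from the 5-O-methyl.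

Alternative 2: Ring C is cut at O1–C8a, C4–C4a and O1–C2, which leads to 3,4,5-trimethoxybenzyne A4 and 3-[3-(benzyloxy)-2,4,5-trimethoxyphenyl]prop-2-ynoic acid A5. In the forward direction fluoride would set A4 free from 3,4,5-trimethoxy-2-(trimethylsilyl)phenyl trifluoromethanesulfonate A6. The carboxylate oxygen of A5 would add to the aryne carbon remote from the flanking methoxy group, the resulting aryl anion would take the acyl carbon, and the liberated phenoxide would cyclise onto the ynone to give 3'-benzyloxy-5,6,7,2',4',5'-hexamethoxyflavone A7. In its favour, this is the most convergent plan, with three bonds formed in one operation, and the methoxy group next to the aryne bond of A4 should direct the addition reliably. Against it, A5 again contains the finished, benzyl-differentiated ring B, so the hard part is untouched. The precursor A6 costs several steps from 1, insertion of A4 competes with plain O-arylation of A5, and A7 still needs both debenzylation and 5-O-demethylation. Compared with the chosen route, this plan is stronger in convergence and in the number of bonds made per step. The chosen route is longer in its linear part, but it solves the 3'-hydroxyl problem, which this alternative leaves to an undefined arene synthesis.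

Alternative 3: The same cyclobutenone logic is applied to ring A. The flavone is cut at C8–C8a and C5–C4a, which gives 2-[3-(benzyloxy)-2,4,5-trimethoxyphenyl]-6-(tributylstannyl)-4H-pyran-4-one A8 and chloride 15. In the forward direction Stille coupling of A8 with 15 would form C8–C8a, and the ketene derived from the coupled cyclobutenone would close C5–C4a onto the pyranone double bond to give 3'-O-benzylpsiadiarabicin A9. In its favour, the ketene carbonyl becomes the chelated 5-hydroxyl directly, so A9 needs no demethylation and only a hydrogenolysis remains; on this point the plan is stronger than the chosen route. Against it, the benzannulation is spent on a hydroxyl that chelation-controlled demethylation delivers anyway, while the 3'-hydroxyl must again be brought in through a benzyl ether on a pre-made ring B. The 6π closure has to engage the vinylogous-ester double bond of a 4-pyranone, and the stannylpyranone A8 has no simple preparation. Both routes share the labile chloride 15 and the same type of risk. The chosen route places the benzannulation on the ring where no classical solution exists and pays for it with one well-precedented final demethylation, which the route to A9 avoids.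

Key step: step 10

Remark: chloride 15 is taken as the racemate and is not stored. Its CHCl configuration and the enol-ether geometry of 10 and 12 (drawn Z) are both lost in step 10, so neither needs to be controlled.

## Route

Step 1
Reactants: 1 3,4,5-trimethoxyphenol
Product: 2 1-(6-hydroxy-2,3,4-trimethoxyphenyl)ethan-1-one
Conditions: AcOH, BF3·OEt2 (3 equiv), 90 °C; aqueous work-up
Reagents that add atoms: acetic acid, CC(=O)O
Why: Friedel–Crafts C-acylation of an electron-rich phenol; the two ortho positions of 1 are equivalent and the para position is blocked, and the difluoroboron chelate of the product ketone should prevent a second acylation.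

Step 2
Reactants: 2 1-(6-hydroxy-2,3,4-trimethoxyphenyl)ethan-1-one; 3 diethyl oxalate
Product: 5 ethyl 5,6,7-trimethoxy-4-oxo-4H-chromene-2-carboxylate, via aryl dioxobutanoate 4 (not isolated)
Conditions: NaOEt, EtOH, reflux; then HCl in EtOH, 70 °C
Reagents that add atoms: none
Why: Crossed Claisen condensation of the methyl ketone enolate with the non-enolisable oxalate should give 4, and acid then closes O1–C2 by cyclodehydration, the standard chromone-2-carboxylate synthesis; brief anhydrous acid should leave the 5-methoxy group in place.

Step 3
Reactants: 5 ethyl 5,6,7-trimethoxy-4-oxo-4H-chromene-2-carboxylate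
Product: 6 5,6,7-trimethoxy-4-oxo-4H-chromene-2-carboxylic acid
Conditions: LiOH, THF/H2O, 0 °C to rt; then 1 M HCl
Reagents that add atoms: lithium hydroxide, [Li+].[OH-]
Why: Saponification of an activated ester; if hydroxide opens the pyranone at C2, acidification should reclose it, because the open form is the dioxo acid that cyclodehydrates to 6.

Step 4
Reactants: 6 5,6,7-trimethoxy-4-oxo-4H-chromene-2-carboxylic acid
Product: 8 2-(2-diazoacetyl)-5,6,7-trimethoxy-4H-chromen-4-one, via chromone-2-carbonyl chloride 7 (not isolated)
Conditions: (COCl)2, cat. DMF, CH2Cl2, 0 °C to rt; evaporate; then CH2N2 (2.2 equiv), Et2O/CH2Cl2, −20 to 0 °C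
Reagents that add atoms: oxalyl chloride, ClC(=O)C(=O)Cl (chlorine of 7); diazomethane, C=[N+]=[N-]
Why: Acid chloride formation through the chloroiminium catalyst, then C-acylation of diazomethane as in the first stage of an Arndt–Eistert sequence, the second equivalent taking up HCl; low temperature and a small excess should limit dipolar addition to the C2=C3 bond.

Step 5
Reactants: 8 2-(2-diazoacetyl)-5,6,7-trimethoxy-4H-chromen-4-one
Product: 9 5,6,7-trimethoxy-2-(2-methoxyacetyl)-4H-chromen-4-one
Conditions: MeOH, Rh2(OAc)4 (1 mol %), CH2Cl2, rt
Reagents that add atoms: methanol, CO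
Why: Rh2(OAc)4 converts the diazoketone into a rhodium carbenoid that inserts into the O–H bond of methanol, a standard route to alpha-alkoxy ketones; with methanol in large excess no other carbenoid pathway should compete.

Step 6
Reactants: 9 5,6,7-trimethoxy-2-(2-methoxyacetyl)-4H-chromen-4-one
Product: 10 (Z)-2-methoxy-1-(5,6,7-trimethoxy-4-oxo-4H-chromen-2-yl)ethenyl trifluoromethanesulfonate
Conditions: KN(SiMe3)2, PhNTf2, THF, −78 to −20 °C; aq. NH4Cl
Reagents that add atoms: N-phenylbis(trifluoromethanesulfonimide), O=S(=O)(N(c1ccccc1)S(=O)(=O)C(F)(F)F)C(F)(F)F
Why: Enol triflate formation from a ketone enolate; the CH2 between carbonyl and methoxy is the only enolisable position of 9, so one constitution results, and chelation of potassium between the enolate and methoxy oxygens should favour the Z enolate (the E isomer would serve equally).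

Step 7
Reactants: 10 (Z)-2-methoxy-1-(5,6,7-trimethoxy-4-oxo-4H-chromen-2-yl)ethenyl trifluoromethanesulfonate; 11 hexabutylditin
Product: 12 5,6,7-trimethoxy-2-[(Z)-2-methoxy-1-(tributylstannyl)ethenyl]-4H-chromen-4-one
Conditions: Pd(PPh3)4 (5 mol %), LiCl, THF, 65 °C; chromatography on Et3N-deactivated silica
Reagents that add atoms: none
Why: Palladium-catalysed stannylation of an enol triflate: oxidative addition of zerovalent palladium to the C–O bond, transmetalation with the ditin (LiCl converting the vinylpalladium triflate into its chloride) and reductive elimination should form the C–Sn bond with retention of alkene geometry.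

Step 8
Reactants: 13 dimethyl squarate
Product: 14 4-hydroxy-2,3-dimethoxycyclobut-2-en-1-one (racemic)
Conditions: LiAlH(OtBu)3 (1.0 equiv), THF, −78 °C; aq. NaHCO3 work-up
Reagents that add atoms: none
Why: 1,2-Hydride addition of a bulky, mild aluminium hydride to one of two equivalent, highly electrophilic carbonyl groups; one equivalent at low temperature should stop at the hydroxyketone, the new stereocentre is formed racemic, and a non-acidic work-up avoids acid-triggered rearrangement to a cyclobutenedione.

Step 9
Reactants: 14 4-hydroxy-2,3-dimethoxycyclobut-2-en-1-one (racemic)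
Product: 15 4-chloro-2,3-dimethoxycyclobut-2-en-1-one (racemic)
Conditions: 1-chloro-N,N,2-trimethylprop-1-en-1-amine, CH2Cl2, 0 °C; solvent exchange to dioxane, used at once
Reagents that add atoms: 1-chloro-N,N,2-trimethylprop-1-en-1-amine, CC(C)=C(Cl)N(C)C
Why: The alpha-chloroenamine turns alcohols into chlorides under neutral conditions through an alkoxyiminium chloride that collapses to alkyl chloride and amide, a method suited to ionisable substrates; no acid is set free, and an allylic isomer of the chloride, should it form, leads to the same palladium allyl species in step 10.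

Step 10
Reactants: 12 5,6,7-trimethoxy-2-[(Z)-2-methoxy-1-(tributylstannyl)ethenyl]-4H-chromen-4-one; 15 4-chloro-2,3-dimethoxycyclobut-2-en-1-one (racemic)
Product: 19 2-(3-hydroxy-2,4,5-trimethoxyphenyl)-5,6,7-trimethoxy-4H-chromen-4-one (5-O-methylpsiadiarabicin), via coupled 4-alkenylcyclobutenone 16 (not isolated), via dienylketene 17 (not isolated), via cyclohexadienone tautomer 18 (not isolated)
Conditions: PdCl2(PhCN)2 (5 mol %), tri(2-furyl)phosphine (10 mol %), dioxane, 50 °C; then 100 °C
Reagents that add atoms: none
Why: Oxidative addition of the allylic C–Cl bond of 15 to zerovalent palladium, generated in the flask from PdCl2(PhCN)2 and tri(2-furyl)phosphine, should give an eta-3 oxocyclobutenyl palladium chloride; transfer of the alkenyl group from tin and reductive elimination then form C1'–C6' in 16. The closest known reaction type is the palladium-catalysed coupling of 4-chlorocyclobutenones with alkenylstannanes followed by thermal rearrangement to phenols, applied here to a 2,3-dialkoxy chloride and a push-pull stannane. On heating, 16 opens by reversible conrotatory 4π electrocyclic cleavage of the bond between the carbonyl carbon and the sp3 carbon to dienylketene 17. Ring B then closes by thermal disrotatory 6π electrocyclisation, the ketene carbon bonding to the methoxy-bearing vinyl terminus (C2'–C3'), and dienone 18 enolises irreversibly to phenol 19. No stereocentre remains, since the sp3 centres of 16 and 18 are transient and racemic. The step needs coupling at the CH terminus of the allyl unit and not at its methoxy-bearing terminus, which the lower steric demand of the CH carbon and the conjugated vinylogous ester of the resulting product should secure. It also needs the alkenyl group to rotate inward on ring opening, which is not a kinetic requirement because the opening is reversible and only the inward isomer is drained by cyclisation. Where the free hydroxyl ends up is decided by constitution alone: the tin-bearing carbon becomes C1', the chlorine-bearing carbon becomes C6', and the cyclobutenone carbonyl carbon has no choice but to become C3'.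

Step 11
Reactants: 19 2-(3-hydroxy-2,4,5-trimethoxyphenyl)-5,6,7-trimethoxy-4H-chromen-4-one
Product: 20 5-hydroxy-2-(3-hydroxy-2,4,5-trimethoxyphenyl)-6,7-dimethoxy-4H-chromen-4-one (psiadiarabicin)
Conditions: BCl3 (2.2 equiv), CH2Cl2, −78 to 0 °C; aqueous work-up
Reagents that add atoms: none
Why: BCl3 binds the C4 carbonyl and the peri 5-methoxy oxygen in a six-membered chelate and chloride removes that methyl group, the classical selective 5-O-demethylation of polymethoxyflavones; one equivalent is taken up by the 3'-phenol, and low temperature should spare the other five methyl ethers.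

## Compound list

1 | 3,4,5-trimethoxyphenol | COc1cc(O)cc(OC)c1OC | starting material
2 | 1-(6-hydroxy-2,3,4-trimethoxyphenyl)ethan-1-one | CC(=O)c1c(O)cc(OC)c(OC)c1OC | intermediate
3 | diethyl oxalate | CCOC(=O)C(=O)OCC | starting material
4 | ethyl 4-(6-hydroxy-2,3,4-trimethoxyphenyl)-2,4-dioxobutanoate | CCOC(=O)C(=O)CC(=O)c1c(O)cc(OC)c(OC)c1OC | intermediate (not isolated)
5 | ethyl 5,6,7-trimethoxy-4-oxo-4H-chromene-2-carboxylate | CCOC(=O)c1cc(=O)c2c(OC)c(OC)c(OC)cc2o1 | intermediate
6 | 5,6,7-trimethoxy-4-oxo-4H-chromene-2-carboxylic acid | OC(=O)c1cc(=O)c2c(OC)c(OC)c(OC)cc2o1 | intermediate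
7 | 5,6,7-trimethoxy-4-oxo-4H-chromene-2-carbonyl chloride | ClC(=O)c1cc(=O)c2c(OC)c(OC)c(OC)cc2o1 | intermediate (not isolated)
8 | 2-(2-diazoacetyl)-5,6,7-trimethoxy-4H-chromen-4-one | [N-]=[N+]=CC(=O)c1cc(=O)c2c(OC)c(OC)c(OC)cc2o1 | intermediate
9 | 5,6,7-trimethoxy-2-(2-methoxyacetyl)-4H-chromen-4-one | COCC(=O)c1cc(=O)c2c(OC)c(OC)c(OC)cc2o1 | intermediate
10 | (Z)-2-methoxy-1-(5,6,7-trimethoxy-4-oxo-4H-chromen-2-yl)ethenyl trifluoromethanesulfonate | CO/C=C(\OS(=O)(=O)C(F)(F)F)c1cc(=O)c2c(OC)c(OC)c(OC)cc2o1 | intermediate
11 | hexabutylditin | CCCC[Sn](CCCC)(CCCC)[Sn](CCCC)(CCCC)CCCC | starting material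
12 | 5,6,7-trimethoxy-2-[(Z)-2-methoxy-1-(tributylstannyl)ethenyl]-4H-chromen-4-one | CO/C=C(\[Sn](CCCC)(CCCC)CCCC)c1cc(=O)c2c(OC)c(OC)c(OC)cc2o1 | intermediate
13 | dimethyl squarate (3,4-dimethoxycyclobut-3-ene-1,2-dione) | COC1=C(OC)C(=O)C1=O | starting material
14 | 4-hydroxy-2,3-dimethoxycyclobut-2-en-1-one (racemic) | COC1=C(OC)C(O)C1=O | intermediate
15 | 4-chloro-2,3-dimethoxycyclobut-2-en-1-one (racemic) | COC1=C(OC)C(Cl)C1=O | intermediate
16 | 2-[(E)-1-(2,3-dimethoxy-4-oxocyclobut-2-en-1-yl)-2-methoxyethenyl]-5,6,7-trimethoxy-4H-chromen-4-one (racemic) | CO/C=C(\C1C(OC)=C(OC)C1=O)c1cc(=O)c2c(OC)c(OC)c(OC)cc2o1 | intermediate (not isolated)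
17 | (3E,5E)-2,3,6-trimethoxy-5-(5,6,7-trimethoxy-4-oxo-4H-chromen-2-yl)hexa-1,3,5-trien-1-one | O=C=C(OC)/C(OC)=C\C(=C/OC)c1cc(=O)c2c(OC)c(OC)c(OC)cc2o1 | intermediate (not isolated)
18 | 2,3,6-trimethoxy-5-(5,6,7-trimethoxy-4-oxo-4H-chromen-2-yl)cyclohexa-2,4-dien-1-one (racemic) | COC1C(=O)C(OC)=C(OC)C=C1c1cc(=O)c2c(OC)c(OC)c(OC)cc2o1 | intermediate (not isolated)
19 | 2-(3-hydroxy-2,4,5-trimethoxyphenyl)-5,6,7-trimethoxy-4H-chromen-4-one (5-O-methylpsiadiarabicin) | COc1cc(-c2cc(=O)c3c(OC)c(OC)c(OC)cc3o2)c(OC)c(O)c1OC | intermediate
20 | 5-hydroxy-2-(3-hydroxy-2,4,5-trimethoxyphenyl)-6,7-dimethoxy-4H-chromen-4-one (psiadiarabicin) | COc1cc(-c2cc(=O)c3c(O)c(OC)c(OC)cc3o2)c(OC)c(O)c1OC | target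

## Step count and least certain steps

Total step count: 11. Longest linear sequence: 9 steps (steps 1 to 7, 10 and 11, from phenol 1); steps 8 and 9 form a two-step branch that joins at step 10.

**Step 10 (the key step).**
- What may go wrong: transfer of the alkenyl group from tin to palladium may be slow, because the stannane is branched at the tin-bearing carbon, electron-poor and attached to a pyranone that can bind the catalyst. During that time chloride 15 can ionise and lose chloromethane, or the stannane can be protodestannylated. Coupling at the methoxy-bearing allyl terminus would lead to an isomeric ring B.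
- Fallback: ring B is built first on a small stannane that carries no pyranone and can be used in excess, and the flavone is then assembled by Claisen chemistry, setting out from 15 and 2 and returning at 19. Chloride 15 is coupled under the step 10 conditions with methyl (Z)-3-methoxy-2-(tributylstannyl)prop-2-enoate F1, which should give methyl 3-hydroxy-2,4,5-trimethoxybenzoate F2 by the same coupling, ring opening and 6π closure. The phenol is protected with chloromethyl methyl ether and iPr2NEt as methyl 2,4,5-trimethoxy-3-(methoxymethoxy)benzoate F3. The lithium dianion of 2 (LiN(SiMe3)2, THF) is acylated by F3 to give 1-(6-hydroxy-2,3,4-trimethoxyphenyl)-3-[2,4,5-trimethoxy-3-(methoxymethoxy)phenyl]propane-1,3-dione F4. HCl in methanol then cyclodehydrates F4 and removes the acetal in the same operation to give 19.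

**Step 9.**
- What may go wrong: ionisation of the C–Cl bond to the alkoxy-stabilised oxocyclobutenyl cation, followed by chloride attack on a methyl group, degrades the reagent to a cyclobutenedione before it can be coupled.
- Fallback: the halide is replaced by an ester that ionises only on palladium, setting out from 14 and returning at 19. Alcohol 14 is acetylated (Ac2O, pyridine) to 2,3-dimethoxy-4-oxocyclobut-2-en-1-yl acetate F5. F5 is coupled with stannane 12 in an allylic-acetate Stille coupling (Pd2(dba)3, LiCl, DMF, 50 °C), which should give 16. Heating then carries 16 through 17 and 18 to 19.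

**Step 4.**
- What may go wrong: 1,3-dipolar cycloaddition of diazomethane to the doubly activated C2=C3 bond, in competition with or after acylation.
- Fallback: diazo chemistry is avoided altogether, setting out from 6 and returning at 9. Acid chloride 7, made from 6 as in step 4, is coupled with tributyl(methoxymethyl)stannane F6 in a palladium-catalysed acylative Stille coupling (PdCl2(PPh3)2, toluene, 80 °C), in which the alpha-alkoxymethyl group transfers in preference to butyl, to give ketone 9 directly.

**Step 11.**
- What may go wrong: over-demethylation. Once boron is bound at O5 it can engage the neighbouring 6-methoxy group, and boron bound to the 3'-phenoxide can deliver cleavage of the flanking 2'- or 4'-methoxy group.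
- Fallback: the 3'-oxygen is masked so that boron can bind only at the carbonyl, setting out from 19 and returning at 20. Phenol 19 is acetylated (Ac2O, pyridine) to its 3'-O-acetate, 2,3,6-trimethoxy-5-(5,6,7-trimethoxy-4-oxo-4H-chromen-2-yl)phenyl acetate F7. BCl3 (1.2 equiv, CH2Cl2, −78 to 0 °C) should then give 3-(5-hydroxy-6,7-dimethoxy-4-oxo-4H-chromen-2-yl)-2,5,6-trimethoxyphenyl acetate F8. Methanolysis (K2CO3, MeOH, rt) gives 20.

## Further compounds

F1 | step 10 | methyl (Z)-3-methoxy-2-(tributylstannyl)prop-2-enoate | CO/C=C(\[Sn](CCCC)(CCCC)CCCC)C(=O)OC
F2 | step 10 | methyl 3-hydroxy-2,4,5-trimethoxybenzoate | COC(=O)c1cc(OC)c(OC)c(O)c1OC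
F3 | step 10 | methyl 2,4,5-trimethoxy-3-(methoxymethoxy)benzoate | COCOc1c(OC)c(OC)cc(C(=O)OC)c1OC
F4 | step 10 | 1-(6-hydroxy-2,3,4-trimethoxyphenyl)-3-[2,4,5-trimethoxy-3-(methoxymethoxy)phenyl]propane-1,3-dione | COCOc1c(OC)c(OC)cc(C(=O)CC(=O)c2c(O)cc(OC)c(OC)c2OC)c1OC
F5 | step 9 | 2,3-dimethoxy-4-oxocyclobut-2-en-1-yl acetate (racemic) | CC(=O)OC1C(OC)=C(OC)C1=O
F6 | step 4 | tributyl(methoxymethyl)stannane | CCCC[Sn](CCCC)(CCCC)COC
F7 | step 11 | 2,3,6-trimethoxy-5-(5,6,7-trimethoxy-4-oxo-4H-chromen-2-yl)phenyl acetate | CC(=O)Oc1c(OC)c(OC)cc(-c2cc(=O)c3c(OC)c(OC)c(OC)cc3o2)c1OC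
F8 | step 11 | 3-(5-hydroxy-6,7-dimethoxy-4-oxo-4H-chromen-2-yl)-2,5,6-trimethoxyphenyl acetate | CC(=O)Oc1c(OC)c(OC)cc(-c2cc(=O)c3c(O)c(OC)c(OC)cc3o2)c1OC
A1 | alternative 1 | methyl 6-[3-(benzyloxy)-2,4,5-trimethoxyphenyl]-2-methyl-4-oxo-4H-pyran-3-carboxylate | COC(=O)c1c(C)oc(-c2cc(OC)c(OC)c(OCc3ccccc3)c2OC)cc1=O
A2 | alternative 1 | methyl methoxyacetate | COCC(=O)OC
A3 | alternative 1 | 3'-benzyloxy-5,7-dihydroxy-6,2',4',5'-tetramethoxyflavone | COc1cc(-c2cc(=O)c3c(O)c(OC)c(O)cc3o2)c(OC)c(OCc2ccccc2)c1OC
A4 | alternative 2 | 3,4,5-trimethoxybenzyne | COC1=C(OC)C(OC)=CC#C1
A5 | alternative 2 | 3-[3-(benzyloxy)-2,4,5-trimethoxyphenyl]prop-2-ynoic acid | OC(=O)C#Cc1cc(OC)c(OC)c(OCc2ccccc2)c1OC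
A6 | alternative 2 | 3,4,5-trimethoxy-2-(trimethylsilyl)phenyl trifluoromethanesulfonate | COc1cc(OS(=O)(=O)C(F)(F)F)c([Si](C)(C)C)c(OC)c1OC
A7 | alternative 2 | 3'-benzyloxy-5,6,7,2',4',5'-hexamethoxyflavone | COc1cc(-c2cc(=O)c3c(OC)c(OC)c(OC)cc3o2)c(OC)c(OCc2ccccc2)c1OC
A8 | alternative 3 | 2-[3-(benzyloxy)-2,4,5-trimethoxyphenyl]-6-(tributylstannyl)-4H-pyran-4-one | CCCC[Sn](CCCC)(CCCC)c1cc(=O)cc(-c2cc(OC)c(OC)c(OCc3ccccc3)c2OC)o1
A9 | alternative 3 | 3'-O-benzylpsiadiarabicin | COc1cc(-c2cc(=O)c3c(O)c(OC)c(OC)cc3o2)c(OC)c(OCc2ccccc2)c1OC
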